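**Plan**

1. Retrosynthetic cuts, in order: (a) the (Z)-coumarate at its Cα=Cβ alkene and at the O15–acyl bond, leaving a C15 allylic alcohol; (b) in one operation the ring-fusion bond C5–C10 and the ring A bond C1–C2 (retro-Diels–Alder), leaving an open-chain triene; (c) the C2=C3 and C10=C1 alkenes, the C4–C15 bond and the C4=C5 alkene, leaving a keto aldehyde that is (R)-limonene with its ring alkene cleaved and its isopropenyl methyl oxidised.
2. Feature that permits cut (b): ring A is a cyclohexene whose alkene C3=C4 (C15 on C4) lies between the ring-fusion carbon C5 (H) and, through C2–C1, the quaternary C10 (CH3). Read backwards, C2=C3–C4=C5 is a diene and C10=C1 a 1,1-disubstituted alkene, and the four carbons joining them (C6–C7–C8–C9) are the rest of ring B. C7, with its acrylate and its arms C6–C5 and C8–C9–C10–CH3, is C4 of limonene after cleavage of the limonene C1=C2 bond.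
3. Forward order: acrylate from limonene (steps 1–4); ring opened (5–6); diene built on the aldehyde arm (7–9); both carbonyl groups methylenated (10); rings B and A closed together (11); coumarate chain joined at O15 as a phosphonoacetate and its Z alkene formed (12–14); both silyl groups removed (15).
4. Stereochemistry: C7 is the untouched stereocentre of (R)-limonene. C5 and C10 arise together in step 11, relative to C7, from a chair-like tether with the acrylate equatorial and anti folding (trans fusion). The diene geometry comes from the E-selective Wittig step and the geometry-retaining iodination/Stille pair. The Z alkene of the coumarate comes from the Still–Gennari olefination.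

Key step: step 11

Remark: carbons are numbered as in the eudesmanes (ring A = C1–C5 and C10, ring B = C5–C10, C11–C13 = acrylate on C7, C14 = methyl on C10, C15 = oxygen-bearing carbon on C4); it is assumed that the epoxide diastereomers of 8 and the diol diastereomers of 9 can be carried on together, since both carbons are cleaved in step 6.

**Route**

Step 1
Reactants: 1 (R)-(+)-limonene
Product: 4 2-[(1R)-4-methylcyclohex-3-en-1-yl]prop-2-en-1-ol, via allyllithium 2 (not isolated), via lithium allyltrimethoxyborate 3 (not isolated)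
Conditions: n-BuLi, TMEDA, hexane, rt; B(OMe)3, THF, −78 → 0 °C; NaOH, 30% H2O2, 0 °C → rt
Reagents that add atoms: n-butyllithium, [Li]CCCC (lithium of 2); trimethyl borate, COB(OC)OC (boron and methoxy groups of 3); hydrogen peroxide, OO (oxygen of 4)
Why: Allylic metalation with n-BuLi·TMEDA takes a proton from the isopropenyl methyl group to give a 2-substituted allyllithium whose two ends are equivalent, and borylation followed by peroxide oxidation (the oxidative 1,2-shift known from hydroboration–oxidation) turns C–Li into C–OH while the C4 stereocentre of limonene is left untouched.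

Step 2
Reactants: 4 2-[(1R)-4-methylcyclohex-3-en-1-yl]prop-2-en-1-ol
Product: 5 2-[(1R)-4-methylcyclohex-3-en-1-yl]prop-2-enal
Conditions: activated MnO2 (excess), CH2Cl2, rt
Reagents that add atoms: none
Why: Activated MnO2 oxidises allylic primary alcohols to enals under neutral conditions and stops at the aldehyde (allylic alcohol oxidation).

Step 3
Reactants: 5 2-[(1R)-4-methylcyclohex-3-en-1-yl]prop-2-enal
Product: 6 2-[(1R)-4-methylcyclohex-3-en-1-yl]prop-2-enoic acid
Conditions: NaClO2, NaH2PO4, 2-methyl-2-butene (excess), t-BuOH/H2O, 0 °C → rt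
Reagents that add atoms: sodium chlorite, [Na+].[O-]Cl=O
Why: Pinnick oxidation converts an enal into the enoic acid without touching either alkene, because the hypochlorous acid that forms is trapped by 2-methyl-2-butene before it can reach the ring alkene.

Step 4
Reactants: 6 2-[(1R)-4-methylcyclohex-3-en-1-yl]prop-2-enoic acid
Product: 7 2-(trimethylsilyl)ethyl 2-[(1R)-4-methylcyclohex-3-en-1-yl]prop-2-enoate
Conditions: Me3SiCH2CH2OH, DCC, DMAP (catalytic), CH2Cl2, 0 °C → rt
Reagents that add atoms: 2-(trimethylsilyl)ethanol, OCC[Si](C)(C)C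
Why: Steglich esterification (carbodiimide activation with DMAP as acyl-transfer catalyst) gives the 2-(trimethylsilyl)ethyl ester, a carboxyl protecting group that stands up to acid, oxidants, organometallic reagents and heat and leaves at the end with fluoride.

Step 5
Reactants: 7 2-(trimethylsilyl)ethyl 2-[(1R)-4-methylcyclohex-3-en-1-yl]prop-2-enoate
Product: 8 2-(trimethylsilyl)ethyl 2-[(3R)-6-methyl-7-oxabicyclo[4.1.0]heptan-3-yl]prop-2-enoate (both epoxide diastereomers)
Conditions: mCPBA, CH2Cl2, 0 °C
Reagents that add atoms: 3-chloroperoxybenzoic acid, OOC(=O)c1cccc(Cl)c1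
Why: Prilezhaev epoxidation is an electrophilic oxygen transfer, so the electron-rich trisubstituted ring alkene reacts and the electron-poor acrylate does not, and the mixture of epoxide diastereomers is of no consequence because both epoxide carbons become carbonyl carbons in step 6.

Step 6
Reactants: 8 2-(trimethylsilyl)ethyl 2-[(3R)-6-methyl-7-oxabicyclo[4.1.0]heptan-3-yl]prop-2-enoate
Product: 10 2-(trimethylsilyl)ethyl (3R)-2-methylidene-6-oxo-3-(2-oxoethyl)heptanoate, via vicinal diol 9 (not isolated)
Conditions: H5IO6, THF/H2O, 0 °C → rt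
Reagents that add atoms: water, O
Why: Periodic acid first opens the epoxide to the vicinal diol and then cleaves it (Malaprade glycol cleavage), which turns the former ring alkene carbons into the C5 aldehyde and the C10 methyl ketone in one flask, as is routine for 1-methylcyclohexene oxides of the limonene type.

Step 7
Reactants: 10 2-(trimethylsilyl)ethyl (3R)-2-methylidene-6-oxo-3-(2-oxoethyl)heptanoate; 11 (triphenylphosphoranylidene)acetaldehyde
Product: 12 2-(trimethylsilyl)ethyl (3R,5E)-2-methylidene-7-oxo-3-(3-oxobutyl)hept-5-enoate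
Conditions: toluene, 75 °C
Reagents that add atoms: 11 (triphenylphosphoranylidene)acetaldehyde, O=CC=P(c1ccccc1)(c1ccccc1)c1ccccc1
Why: Wittig olefination with the formyl-stabilised ylide is E-selective and, at this temperature, takes the aldehyde and leaves the methyl ketone alone, and a near-stoichiometric amount of ylide keeps the product enal from being homologated a second time.

Step 8
Reactants: 12 2-(trimethylsilyl)ethyl (3R,5E)-2-methylidene-7-oxo-3-(3-oxobutyl)hept-5-enoate
Product: 13 2-(trimethylsilyl)ethyl (3R,5Z)-6-iodo-2-methylidene-7-oxo-3-(3-oxobutyl)hept-5-enoate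
Conditions: I2, pyridine, DMAP (catalytic), CH2Cl2, 0 °C → rt
Reagents that add atoms: iodine, [I][I]
Why: Alpha-iodination of an enal by the addition–iodination–elimination sequence of the Baylis–Hillman type (the amine adds at C5, the enolate is iodinated at C4, the amine leaves) gives the Z iodo enal with the formyl group still trans to C6 as the more stable isomer, while the acrylate, which has no alpha hydrogen, and the weakly enolised ketone are not touched under these non-aqueous conditions.

Step 9
Reactants: 13 2-(trimethylsilyl)ethyl (3R,5Z)-6-iodo-2-methylidene-7-oxo-3-(3-oxobutyl)hept-5-enoate; 14 (tributylstannyl)methanol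
Product: 15 2-(trimethylsilyl)ethyl (3R,5E)-6-(hydroxymethyl)-2-methylidene-7-oxo-3-(3-oxobutyl)hept-5-enoate
Conditions: Pd(PPh3)4 (catalytic), CuI (catalytic), DMF, 50 °C
Reagents that add atoms: 14 (tributylstannyl)methanol, OC[Sn](CCCC)(CCCC)CCCC
Why: Migita–Kosugi–Stille coupling, in which zerovalent palladium inserts into the activated vinyl C–I bond, the hydroxymethyl group is transferred from tin in preference to butyl (helped by CuI) and reductive elimination keeps the alkene geometry, so that C15 ends up cis to C6 and the formyl group stays trans to it (the descriptor changes from Z to E only through the priority rules).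

Step 10
Reactants: 15 2-(trimethylsilyl)ethyl (3R,5E)-6-(hydroxymethyl)-2-methylidene-7-oxo-3-(3-oxobutyl)hept-5-enoate
Product: 16 2-(trimethylsilyl)ethyl (3R,5Z)-6-(hydroxymethyl)-2-methylidene-3-(3-methylbut-3-en-1-yl)octa-5,7-dienoate
Conditions: Zn, CH2Br2, TiCl4 (preformed reagent, excess), THF/CH2Cl2, 0 °C → rt
Reagents that add atoms: dibromomethane, BrCBr
Why: Takai–Lombardo methylenation with the non-basic geminal dimetal reagent from Zn, CH2Br2 and TiCl4 converts both the formyl group (into C3=C2) and the methyl ketone (into C10=C1) without enolisation, conjugate addition to the acrylate or attack on the ester, and a free hydroxyl group is tolerated.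

Step 11
Reactants: 16 2-(trimethylsilyl)ethyl (3R,5Z)-6-(hydroxymethyl)-2-methylidene-3-(3-methylbut-3-en-1-yl)octa-5,7-dienoate
Product: 17 2-(trimethylsilyl)ethyl 2-[(2R,4aR,8aR)-8-(hydroxymethyl)-4a-methyl-1,2,3,4,4a,5,6,8a-octahydronaphthalen-2-yl]prop-2-enoate
Conditions: o-dichlorobenzene (degassed, 5 mM), BHT, 190–200 °C, sealed base-washed vessel, Ar
Reagents that add atoms: none
Why: On heating, the triene should undergo a concerted, suprafacial [4+2] cycloaddition in which the diene C2=C3–C4=C5 adds across the unactivated 1,1-disubstituted alkene C10=C1 and forms C5–C10 and C1–C2 in one event; the closest known reaction type is the thermal type 1 intramolecular Diels–Alder reaction of deca-1,7,9-trienes with a methyl-bearing dienophile, which gives angular-methyl octalins. Ring B closes as a six-membered carbocycle from the four-carbon tether C6–C9 and the new C5–C10 bond (fused mode, chair-like tether), and ring A closes at the same time as the cyclohexene C1–C2–C3=C4–C5–C10, its alkene arriving at C3=C4 with C15 on C4. The new centres C5 and C10 are set relative to each other by the anti folding (tether exo), which places the diene carbon C4 and the alkene carbon C1 both equatorial on the developing chair and so makes H-5 and the C10 methyl trans-diaxial (trans ring fusion). They are set relative to C7 by the equatorial position of the C7 acrylate on that chair, which puts the axial C10 methyl on the same face as the acrylate and leaves C7 itself untouched. The step needs the anti over the syn folding, and in the syn folding the diene would sit axially over the tether with its C4 hydroxymethyl arm against the axial hydrogens at C7 and C9, so the C4 substituent acts as a built-in steric control element and the cis-fused isomers are expected as minor products to be removed by chromatography. Competing paths are closed by the substrate and the conditions, since C6 is held on the outer position of the diene by the 5Z geometry (no 1,5-hydrogen shift), the alpha-substituted acrylate is tied to the diene by only two atoms and cannot reach it, and high dilution, BHT and base-washed glass keep intermolecular addition and acid-induced diene isomerisation down.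

Step 12
Reactants: 18 methyl bis(2,2,2-trifluoroethyl)phosphonoacetate
Product: 19 bis(2,2,2-trifluoroethyl)phosphonoacetic acid
Conditions: pig liver esterase, phosphate buffer pH 7.5, rt; then pH 2, EtOAc extraction
Reagents that add atoms: water, O
Why: Enzymatic ester hydrolysis with a carboxylesterase at neutral pH cleaves the carboxylic methyl ester only, whereas hydroxide would also displace trifluoroethoxide from phosphorus.

Step 13
Reactants: 17 2-(trimethylsilyl)ethyl 2-[(2R,4aR,8aR)-8-(hydroxymethyl)-4a-methyl-1,2,3,4,4a,5,6,8a-octahydronaphthalen-2-yl]prop-2-enoate; 19 bis(2,2,2-trifluoroethyl)phosphonoacetic acid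
Product: 20 2-(trimethylsilyl)ethyl 2-[(2R,4aR,8aR)-8-[({[bis(2,2,2-trifluoroethoxy)phosphoryl]acetyl}oxy)methyl]-4a-methyl-1,2,3,4,4a,5,6,8a-octahydronaphthalen-2-yl]prop-2-enoate
Conditions: DCC, DMAP (catalytic), CH2Cl2, 0 °C → rt
Reagents that add atoms: 19 bis(2,2,2-trifluoroethyl)phosphonoacetic acid, OC(=O)CP(=O)(OCC(F)(F)F)OCC(F)(F)F
Why: Steglich esterification of the primary allylic alcohol with the phosphonoacetic acid, which is activated by the carbodiimide, joins the two-carbon acyl unit to O15 under neutral conditions that leave both alkenes and the silyl ester alone.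

Step 14
Reactants: 20 the C15 phosphonoacetate named in step 13; 21 4-(tert-butyldimethylsilyloxy)benzaldehyde
Product: 22 2-(trimethylsilyl)ethyl 2-[(2R,4aR,8aR)-8-[({(2Z)-3-[4-(tert-butyldimethylsilyloxy)phenyl]prop-2-enoyl}oxy)methyl]-4a-methyl-1,2,3,4,4a,5,6,8a-octahydronaphthalen-2-yl]prop-2-enoate
Conditions: KN(SiMe3)2, 18-crown-6, THF, −78 °C
Reagents that add atoms: 21 4-(tert-butyldimethylsilyloxy)benzaldehyde, O=Cc1ccc(O[Si](C)(C)C(C)(C)C)cc1
Why: Still–Gennari olefination, in which the potassium enolate of the bis(trifluoroethyl) phosphonoacetate, kept free of its counter-ion by 18-crown-6, adds to the aromatic aldehyde under kinetic control and the electron-poor phosphonate eliminates faster than the adducts can equilibrate, which gives the Z alkene.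

Step 15
Reactants: 22 the doubly silyl-protected Z coumarate named in step 14
Product: 23 2-[(2R,4aR,8aR)-8-[({(2Z)-3-(4-hydroxyphenyl)prop-2-enoyl}oxy)methyl]-4a-methyl-1,2,3,4,4a,5,6,8a-octahydronaphthalen-2-yl]prop-2-enoic acid (CNP0183482.1)
Conditions: tris(dimethylamino)sulfonium difluorotrimethylsilicate [(Me2N)3S][Me3SiF2] (TASF), DMF, 0 °C → rt, dark; AcOH/NaOAc buffer (pH 5)
Reagents that add atoms: none
Why: Fluoride-induced desilylation removes both protecting groups in one operation, the aryl silyl ether by attack at silicon and the 2-(trimethylsilyl)ethyl ester by attack at silicon with fragmentation to ethene and the carboxylate, and the mild, non-hydroxylic fluoride source, low temperature and exclusion of light are chosen to spare the allylic ester and the Z alkene.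

**Compound list**

1 | (R)-(+)-limonene | CC(=C)[C@@H]1CCC(C)=CC1 | starting material
2 | 10-lithiolimonene (allyllithium; not isolated) | [Li]CC(=C)[C@@H]1CCC(C)=CC1 | intermediate
3 | lithium trimethoxy{2-[(1R)-4-methylcyclohex-3-en-1-yl]prop-2-en-1-yl}borate (not isolated) | [Li+].CO[B-](OC)(OC)CC(=C)[C@@H]1CCC(C)=CC1 | intermediate
4 | 2-[(1R)-4-methylcyclohex-3-en-1-yl]prop-2-en-1-ol | OCC(=C)[C@@H]1CCC(C)=CC1 | intermediate
5 | 2-[(1R)-4-methylcyclohex-3-en-1-yl]prop-2-enal | O=CC(=C)[C@@H]1CCC(C)=CC1 | intermediate
6 | 2-[(1R)-4-methylcyclohex-3-en-1-yl]prop-2-enoic acid | OC(=O)C(=C)[C@@H]1CCC(C)=CC1 | intermediate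
7 | 2-(trimethylsilyl)ethyl 2-[(1R)-4-methylcyclohex-3-en-1-yl]prop-2-enoate | C=C(C(=O)OCC[Si](C)(C)C)[C@@H]1CCC(C)=CC1 | intermediate
8 | 2-(trimethylsilyl)ethyl 2-[(3R)-6-methyl-7-oxabicyclo[4.1.0]heptan-3-yl]prop-2-enoate (both epoxide diastereomers) | C=C(C(=O)OCC[Si](C)(C)C)[C@@H]1CCC2(C)OC2C1 | intermediate
9 | 2-(trimethylsilyl)ethyl 2-[(1R)-3,4-dihydroxy-4-methylcyclohexyl]prop-2-enoate (diol diastereomers; not isolated) | C=C(C(=O)OCC[Si](C)(C)C)[C@@H]1CCC(C)(O)C(O)C1 | intermediate
10 | 2-(trimethylsilyl)ethyl (3R)-2-methylidene-6-oxo-3-(2-oxoethyl)heptanoate | C=C(C(=O)OCC[Si](C)(C)C)[C@@H](CC=O)CCC(C)=O | intermediate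
11 | (triphenylphosphoranylidene)acetaldehyde | O=CC=P(c1ccccc1)(c1ccccc1)c1ccccc1 | starting material
12 | 2-(trimethylsilyl)ethyl (3R,5E)-2-methylidene-7-oxo-3-(3-oxobutyl)hept-5-enoate | C=C(C(=O)OCC[Si](C)(C)C)[C@@H](C/C=C/C=O)CCC(C)=O | intermediate
13 | 2-(trimethylsilyl)ethyl (3R,5Z)-6-iodo-2-methylidene-7-oxo-3-(3-oxobutyl)hept-5-enoate | C=C(C(=O)OCC[Si](C)(C)C)[C@@H](C/C=C(I)/C=O)CCC(C)=O | intermediate
14 | (tributylstannyl)methanol | OC[Sn](CCCC)(CCCC)CCCC | starting material
15 | 2-(trimethylsilyl)ethyl (3R,5E)-6-(hydroxymethyl)-2-methylidene-7-oxo-3-(3-oxobutyl)hept-5-enoate | C=C(C(=O)OCC[Si](C)(C)C)[C@@H](C/C=C(CO)/C=O)CCC(C)=O | intermediate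
16 | 2-(trimethylsilyl)ethyl (3R,5Z)-6-(hydroxymethyl)-2-methylidene-3-(3-methylbut-3-en-1-yl)octa-5,7-dienoate | C=C(C(=O)OCC[Si](C)(C)C)[C@@H](C/C=C(CO)/C=C)CCC(C)=C | intermediate
17 | 2-(trimethylsilyl)ethyl 2-[(2R,4aR,8aR)-8-(hydroxymethyl)-4a-methyl-1,2,3,4,4a,5,6,8a-octahydronaphthalen-2-yl]prop-2-enoate | C=C(C(=O)OCC[Si](C)(C)C)[C@@H]1CC[C@@]2(C)CCC=C(CO)[C@@H]2C1 | intermediate
18 | methyl bis(2,2,2-trifluoroethyl)phosphonoacetate | COC(=O)CP(=O)(OCC(F)(F)F)OCC(F)(F)F | starting material
19 | bis(2,2,2-trifluoroethyl)phosphonoacetic acid | OC(=O)CP(=O)(OCC(F)(F)F)OCC(F)(F)F | intermediate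
20 | 2-(trimethylsilyl)ethyl 2-[(2R,4aR,8aR)-8-[({[bis(2,2,2-trifluoroethoxy)phosphoryl]acetyl}oxy)methyl]-4a-methyl-1,2,3,4,4a,5,6,8a-octahydronaphthalen-2-yl]prop-2-enoate | C=C(C(=O)OCC[Si](C)(C)C)[C@@H]1CC[C@@]2(C)CCC=C(COC(=O)CP(=O)(OCC(F)(F)F)OCC(F)(F)F)[C@@H]2C1 | intermediate
21 | 4-(tert-butyldimethylsilyloxy)benzaldehyde | O=Cc1ccc(O[Si](C)(C)C(C)(C)C)cc1 | starting material
22 | 2-(trimethylsilyl)ethyl 2-[(2R,4aR,8aR)-8-[({(2Z)-3-[4-(tert-butyldimethylsilyloxy)phenyl]prop-2-enoyl}oxy)methyl]-4a-methyl-1,2,3,4,4a,5,6,8a-octahydronaphthalen-2-yl]prop-2-enoate | C=C(C(=O)OCC[Si](C)(C)C)[C@@H]1CC[C@@]2(C)CCC=C(COC(=O)/C=C\c3ccc(O[Si](C)(C)C(C)(C)C)cc3)[C@@H]2C1 | intermediate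
23 | 2-[(2R,4aR,8aR)-8-[({(2Z)-3-(4-hydroxyphenyl)prop-2-enoyl}oxy)methyl]-4a-methyl-1,2,3,4,4a,5,6,8a-octahydronaphthalen-2-yl]prop-2-enoic acid (CNP0183482.1) | C=C(C(=O)O)[C@@H]1CC[C@@]2(C)CCC=C(COC(=O)/C=C\c3ccc(O)cc3)[C@@H]2C1 | target

**Step count and risks**

Total step count: 15. Longest linear sequence: 14 steps (steps 1–11 and 13–15, from 1 to 23); step 12 is a one-step side branch.

Steps most likely to fail:

Step 11. The anti and the syn folding of the tether may be poorly discriminated, and so may the two faces defined by the C7 substituent, because the dienophile is unactivated and carries a methyl group of similar size to the tether carbon; the free dienyl alcohol may also degrade during long heating. The fallback sets out from 16 and turns the C15 oxygen into a larger steric control element. Silylation (TBSCl, imidazole, DMF) should give 2-(trimethylsilyl)ethyl (3R,5Z)-6-[(tert-butyldimethylsilyloxy)methyl]-2-methylidene-3-(3-methylbut-3-en-1-yl)octa-5,7-dienoate F1, whose bulkier C4 arm raises the cost of the syn folding in which the diene lies axially over the tether. Heating F1 as in step 11 should give 2-(trimethylsilyl)ethyl 2-[(2R,4aR,8aR)-8-[(tert-butyldimethylsilyloxy)methyl]-4a-methyl-1,2,3,4,4a,5,6,8a-octahydronaphthalen-2-yl]prop-2-enoate F2. HF·pyridine in THF/pyridine, which leaves the 2-(trimethylsilyl)ethyl ester alone, then brings the route back at 17.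

Step 9. Transfer of the sp3 hydroxymethyl group from tin may be slow, which would leave the vinylpalladium intermediate time for protodeiodination, loss of alkene geometry or insertion into the nearby acrylate. The fallback sets out from 10, brings C15 in as a methyl group and oxidises it after the rings are closed. Wittig reaction of 10 with commercial 2-(triphenylphosphoranylidene)propanal (toluene, 80 °C) should give 2-(trimethylsilyl)ethyl (3R,5E)-6-methyl-2-methylidene-7-oxo-3-(3-oxobutyl)hept-5-enoate F3. Methylenation with Zn, CH2Br2 and TiCl4 as in step 10 should give 2-(trimethylsilyl)ethyl (3R,5E)-6-methyl-2-methylidene-3-(3-methylbut-3-en-1-yl)octa-5,7-dienoate F4. Heating as in step 11 should give 2-(trimethylsilyl)ethyl 2-[(2R,4aR,8aR)-4a,8-dimethyl-1,2,3,4,4a,5,6,8a-octahydronaphthalen-2-yl]prop-2-enoate F5. Allylic oxidation with catalytic SeO2 and t-BuOOH in CH2Cl2, which should take the methyl group on the more substituted alkene carbon C4 in preference to the ring-fusion methine C5, comes back to the route at 17.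

Step 15. While the phenol is present as its phenoxide the coumarate may isomerise thermally from Z to E, and fluoride may also cleave the allylic ester. The fallback sets out from 22 and fixes the alkene geometry after deprotection instead of carrying it through. 22 is desilylated as in step 15 without regard to geometry, which would give the target mixed with 2-[(2R,4aR,8aR)-8-[({(2E)-3-(4-hydroxyphenyl)prop-2-enoyl}oxy)methyl]-4a-methyl-1,2,3,4,4a,5,6,8a-octahydronaphthalen-2-yl]prop-2-enoic acid F6. The mixture is irradiated at about 310–365 nm in acetonitrile to the photostationary state (direct E/Z photoisomerisation of 4-hydroxycinnamate esters, a wavelength at which the acrylic acid does not absorb). 23 is isolated by reverse-phase HPLC in the dark, and recovered F6 is irradiated again.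

**Further compounds**

F1 | step 11 | 2-(trimethylsilyl)ethyl (3R,5Z)-6-[(tert-butyldimethylsilyloxy)methyl]-2-methylidene-3-(3-methylbut-3-en-1-yl)octa-5,7-dienoate | C=C(C(=O)OCC[Si](C)(C)C)[C@@H](C/C=C(CO[Si](C)(C)C(C)(C)C)/C=C)CCC(C)=C
F2 | step 11 | 2-(trimethylsilyl)ethyl 2-[(2R,4aR,8aR)-8-[(tert-butyldimethylsilyloxy)methyl]-4a-methyl-1,2,3,4,4a,5,6,8a-octahydronaphthalen-2-yl]prop-2-enoate | C=C(C(=O)OCC[Si](C)(C)C)[C@@H]1CC[C@@]2(C)CCC=C(CO[Si](C)(C)C(C)(C)C)[C@@H]2C1
F3 | step 9 | 2-(trimethylsilyl)ethyl (3R,5E)-6-methyl-2-methylidene-7-oxo-3-(3-oxobutyl)hept-5-enoate | C=C(C(=O)OCC[Si](C)(C)C)[C@@H](C/C=C(C)/C=O)CCC(C)=O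
F4 | step 9 | 2-(trimethylsilyl)ethyl (3R,5E)-6-methyl-2-methylidene-3-(3-methylbut-3-en-1-yl)octa-5,7-dienoate | C=C(C(=O)OCC[Si](C)(C)C)[C@@H](C/C=C(C)/C=C)CCC(C)=C
F5 | step 9 | 2-(trimethylsilyl)ethyl 2-[(2R,4aR,8aR)-4a,8-dimethyl-1,2,3,4,4a,5,6,8a-octahydronaphthalen-2-yl]prop-2-enoate | C=C(C(=O)OCC[Si](C)(C)C)[C@@H]1CC[C@@]2(C)CCC=C(C)[C@@H]2C1
F6 | step 15 | 2-[(2R,4aR,8aR)-8-[({(2E)-3-(4-hydroxyphenyl)prop-2-enoyl}oxy)methyl]-4a-methyl-1,2,3,4,4a,5,6,8a-octahydronaphthalen-2-yl]prop-2-enoic acid | C=C(C(=O)O)[C@@H]1CC[C@@]2(C)CCC=C(COC(=O)/C=C/c3ccc(O)cc3)[C@@H]2C1
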